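**Retrosynthetic overview**
- The last bond made is the ester C–O between (2E,6S)-6-hydroxy-2,6-dimethylocta-2,7-dienoic acid and the neopentyl alcohol on a 2-methoxy-1,4-naphthoquinone. The acidic 2-OH stays masked as OMe until the final step.
- The strategy rests on the 2-hydroxy-1,4-naphthoquinone ring (ring B). Its C1–C4, with oxygen on C2 and the CH2 of the CH2–C(CH3)2 chain on C3, are the four carbons of dimethyl squarate.
- The hindered C3–CH2 bond is made first, with the neopentyl carbon as a nucleophile (alkyllithium added to the squarate). Phenyllithium then brings in ring A.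
- Ring B is closed by thermal ring expansion of the 4-hydroxy-4-phenylcyclobutenone, followed by oxidation to the quinone.
- The acid comes from geraniol: Sharpless epoxidation sets the (S) carbinol, reductive epoxide opening gives (S)-linalool, and SeO2 then Pinnick oxidation give the E-enoic acid.

Key step: step 5

Remark on the chemistry: the target is taken as the drawn 2-hydroxy-1,4-quinone tautomer, (S) at the tertiary carbinol, E at the enoate. The carbinol carbon of the cyclobutenone intermediates is racemic and is erased in step 5.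

**Step 1**
Reactants: 1 3-bromo-2,2-dimethylpropan-1-ol
Product: 2 (3-bromo-2,2-dimethylpropoxy)(tert-butyl)dimethylsilane
Conditions: TBSCl, imidazole, DMF, 0 °C to rt
Reagents that add atoms: tert-butyldimethylsilyl chloride, CC(C)(C)[Si](C)(C)Cl
Why: Imidazole-promoted silylation of a primary alcohol should be clean because the neopentyl bromide is inert to substitution under these conditions.

**Step 2**
Reactants: 2 (3-bromo-2,2-dimethylpropoxy)(tert-butyl)dimethylsilane, 3 dimethyl squarate (3,4-dimethoxycyclobut-3-ene-1,2-dione)
Product: 5 rac-4-[3-(tert-butyldimethylsilyloxy)-2,2-dimethylpropyl]-4-hydroxy-2,3-dimethoxycyclobut-2-en-1-one, via alkyllithium 4 (not isolated)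
Conditions: t-BuLi (2.1 equiv), Et2O/pentane, −78 °C; cannulate into 3 in THF, −78 °C; aq NH4Cl
Reagents that add atoms: none
Why: Lithium–bromine exchange at a primary carbon with no β-hydrogen (the second equivalent of t-BuLi destroys the tert-butyl bromide) gives a γ-silyloxy alkyllithium that should add 1,2 to one of the two equivalent vinylogous-ester carbonyls of the squarate ester, the resulting alkoxide shielding the ring from a second addition.

**Step 3**
Reactants: 5 rac-4-[3-(tert-butyldimethylsilyloxy)-2,2-dimethylpropyl]-4-hydroxy-2,3-dimethoxycyclobut-2-en-1-one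
Product: 7 3-[3-(tert-butyldimethylsilyloxy)-2,2-dimethylpropyl]-4-methoxycyclobut-3-ene-1,2-dione, via tertiary trifluoroacetate 6 (not isolated)
Conditions: TFAA, pyridine, Et2O, −78 to 0 °C; then H2O/NaHCO3, rt
Reagents that add atoms: water, O
Why: O-Trifluoroacetylation makes the tertiary hydroxyl a leaving group, ionisation gives a methoxy-stabilised cyclobutenyl cation that water captures at the distal methoxy-bearing carbon, and loss of methanol should deliver the cyclobutenedione (the known squarate-adduct rearrangement) under conditions too mild to cleave the silyl ether.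

**Step 4**
Reactants: 7 3-[3-(tert-butyldimethylsilyloxy)-2,2-dimethylpropyl]-4-methoxycyclobut-3-ene-1,2-dione, 8 phenyllithium
Product: 9 rac-2-[3-(tert-butyldimethylsilyloxy)-2,2-dimethylpropyl]-4-hydroxy-3-methoxy-4-phenylcyclobut-2-en-1-one
Conditions: PhLi (1.05 equiv), THF, −78 °C; aq NH4Cl
Reagents that add atoms: none
Why: 1,2-Addition of the aryllithium should occur at the ketone-like carbonyl attached to the methoxy-bearing carbon rather than at the vinylogous-ester carbonyl, and because the phenyl ring is unsubstituted either regiochemistry would lead to the same naphthoquinone.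

**Step 5**
Reactants: 9 rac-2-[3-(tert-butyldimethylsilyloxy)-2,2-dimethylpropyl]-4-hydroxy-3-methoxy-4-phenylcyclobut-2-en-1-one
Product: 12 2-[3-(tert-butyldimethylsilyloxy)-2,2-dimethylpropyl]-3-methoxynaphthalene-1,4-diol, via vinylketene 10 (not isolated), via bicyclic dienone 11 (not isolated)
Conditions: degassed p-xylene, reflux (138 °C), Ar
Reagents that add atoms: none
Why: Heating opens the strained cyclobutenone by a thermal conrotatory 4π electrocyclic cleavage of the C1–C4 bond, and the donor hydroxyl on C4 rotates outward (torquoselectivity), so the phenyl group of vinylketene 10 lies cis to the ketene. The ketene C=C, the enol C=C and one ipso–ortho bond of the phenyl ring then undergo a thermal disrotatory 6π electrocyclisation that joins the ketene carbon to the ortho carbon and closes the six-membered ring B onto ring A; tautomerisation of dienone 11 restores aromaticity and gives the 1,4-diol. The closest known reaction type is the thermal ring expansion of squarate-derived 4-aryl-4-hydroxycyclobutenones to 1,4-naphthohydroquinones (squarate benzannulation). No new stereocentre is formed, and the racemic carbinol carbon becomes an sp2 carbon of ring B. The step needs outward rotation of the hydroxyl and closure onto the arene in preference to other ketene reactions, which the hydroxyl donor, the two equivalent ortho positions of the phenyl ring and a dilute non-nucleophilic medium should secure. The methoxy group and the neopentyl chain already sit on the carbons that become C2 and C3, and the silyl ether and the quaternary carbon are thermally inert.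

**Step 6**
Reactants: 12 2-[3-(tert-butyldimethylsilyloxy)-2,2-dimethylpropyl]-3-methoxynaphthalene-1,4-diol
Product: 13 2-[3-(tert-butyldimethylsilyloxy)-2,2-dimethylpropyl]-3-methoxynaphthalene-1,4-dione
Conditions: Ag2O, Na2SO4, Et2O, rt (crude 12 used directly)
Reagents that add atoms: none
Why: The electron-rich 1,4-hydroquinone should be oxidised to the quinone by Ag2O under neutral conditions that leave the silyl ether and the vinylogous methyl ester untouched.

**Step 7**
Reactants: 13 2-[3-(tert-butyldimethylsilyloxy)-2,2-dimethylpropyl]-3-methoxynaphthalene-1,4-dione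
Product: 14 2-(3-hydroxy-2,2-dimethylpropyl)-3-methoxynaphthalene-1,4-dione
Conditions: HF·pyridine, pyridine, THF, 0 °C to rt
Reagents that add atoms: none
Why: Buffered fluoride desilylation frees the primary alcohol without ever forming an alkoxide, which could otherwise add to the methoxy-bearing quinone carbon and expel methoxide to give a pyran-fused quinone.

**Step 8**
Reactants: 15 geraniol
Product: 16 (2S,3S)-2,3-epoxygeraniol
Conditions: Ti(OiPr)4 (cat.), L-(+)-diethyl tartrate (cat.), t-BuOOH, 4 Å MS, CH2Cl2, −20 °C
Reagents that add atoms: tert-butyl hydroperoxide, CC(C)(C)OO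
Why: Sharpless asymmetric epoxidation is directed by the allylic hydroxyl to the 2,3-alkene only, and the L-(+)-tartrate titanium complex controls the face of oxygen delivery so that the (2S,3S)-epoxide, and with it the future carbinol centre C3, is set by the reagent.

**Step 9**
Reactants: 16 (2S,3S)-2,3-epoxygeraniol
Product: 17 (2R,3S)-2,3-epoxy-1-iodo-3,7-dimethyloct-6-ene
Conditions: PPh3, I2, imidazole, Et2O/MeCN, 0 °C
Reagents that add atoms: iodine, II
Why: Appel-type iodination through the alkoxyphosphonium salt displaces only at the primary carbon, so both epoxide centres are untouched (the C2 descriptor changes by priority only).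

**Step 10**
Reactants: 17 (2R,3S)-2,3-epoxy-1-iodo-3,7-dimethyloct-6-ene
Product: 18 (S)-linalool
Conditions: activated Zn dust, EtOH, reflux; aq NH4Cl
Reagents that add atoms: none
Why: Zinc insertion into the C–I bond followed by β-elimination opens the epoxide to the tertiary allylic alcohol (reductive epoxide opening), and because the C3–O bond is never broken the (S) configuration is retained.

**Step 11**
Reactants: 18 (S)-linalool
Product: 19 (2E,6S)-6-hydroxy-2,6-dimethylocta-2,7-dienal
Conditions: SeO2 (1.1 equiv), 1,4-dioxane/EtOH, 80 °C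
Reagents that add atoms: selenium dioxide, O=[Se]=O
Why: Selenium dioxide allylic oxidation (ene reaction, then 2,3-sigmatropic shift) should attack the E-methyl group of the electron-rich trisubstituted alkene and carry on to the E-enal, the vinyl group having no allylic hydrogen.

**Step 12**
Reactants: 19 (2E,6S)-6-hydroxy-2,6-dimethylocta-2,7-dienal
Product: 20 (2E,6S)-6-hydroxy-2,6-dimethylocta-2,7-dienoic acid
Conditions: NaClO2, NaH2PO4, 2-methyl-2-butene, t-BuOH/H2O, 0 °C to rt
Reagents that add atoms: sodium chlorite, [Na+].[O-]Cl=O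
Why: Pinnick oxidation converts the enal to the acid without touching the alkenes or the tertiary allylic alcohol, the alkene scavenger removing hypochlorous acid, and the E geometry is retained.

**Step 13**
Reactants: 20 (2E,6S)-6-hydroxy-2,6-dimethylocta-2,7-dienoic acid, 14 2-(3-hydroxy-2,2-dimethylpropyl)-3-methoxynaphthalene-1,4-dione
Product: 22 3-(3-methoxy-1,4-dioxo-1,4-dihydronaphthalen-2-yl)-2,2-dimethylpropyl (2E,6S)-6-hydroxy-2,6-dimethylocta-2,7-dienoate, via mixed anhydride 21 (not isolated)
Conditions: 2,4,6-trichlorobenzoyl chloride, Et3N, THF, rt; then 14, DMAP, toluene, rt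
Reagents that add atoms: none
Why: Yamaguchi esterification should acylate the primary neopentyl alcohol through the mixed anhydride and DMAP acyl transfer, while the tertiary allylic alcohol is too hindered to compete and the E-alkene prevents lactonisation.

**Step 14**
Reactants: 22 3-(3-methoxy-1,4-dioxo-1,4-dihydronaphthalen-2-yl)-2,2-dimethylpropyl (2E,6S)-6-hydroxy-2,6-dimethylocta-2,7-dienoate
Product: 23 target CNP0111177.1, 3-(3-hydroxy-1,4-dioxo-1,4-dihydronaphthalen-2-yl)-2,2-dimethylpropyl (2E,6S)-6-hydroxy-2,6-dimethylocta-2,7-dienoate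
Conditions: LiOH·H2O (3 equiv), THF/H2O, 0 °C; then cold 1 M HCl to pH 3
Reagents that add atoms: lithium hydroxide, [Li+].[OH-]
Why: Hydroxide adds to C2 of the vinylogous methyl ester and expels methoxide (addition–elimination) to give the delocalised hydroxyquinone anion, which should form faster than saponification of the hindered α-methyl enoate of a neopentyl alcohol.

**Compound list**
1 | 3-bromo-2,2-dimethylpropan-1-ol | OCC(C)(C)CBr | starting material
2 | (3-bromo-2,2-dimethylpropoxy)(tert-butyl)dimethylsilane | CC(C)(C)[Si](C)(C)OCC(C)(C)CBr | intermediate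
3 | dimethyl squarate | COC1=C(OC)C(=O)C1=O | starting material
4 | [3-(tert-butyldimethylsilyloxy)-2,2-dimethylpropyl]lithium | [Li]CC(C)(C)CO[Si](C)(C)C(C)(C)C | intermediate
5 | rac-4-[3-(tert-butyldimethylsilyloxy)-2,2-dimethylpropyl]-4-hydroxy-2,3-dimethoxycyclobut-2-en-1-one | COC1=C(OC)C(O)(CC(C)(C)CO[Si](C)(C)C(C)(C)C)C1=O | intermediate
6 | trifluoroacetate ester of 5 at the tertiary hydroxyl | COC1=C(OC)C(OC(=O)C(F)(F)F)(CC(C)(C)CO[Si](C)(C)C(C)(C)C)C1=O | intermediate
7 | 3-[3-(tert-butyldimethylsilyloxy)-2,2-dimethylpropyl]-4-methoxycyclobut-3-ene-1,2-dione | COC1=C(CC(C)(C)CO[Si](C)(C)C(C)(C)C)C(=O)C1=O | intermediate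
8 | phenyllithium | [Li]c1ccccc1 | starting material
9 | rac-2-[3-(tert-butyldimethylsilyloxy)-2,2-dimethylpropyl]-4-hydroxy-3-methoxy-4-phenylcyclobut-2-en-1-one | COC1=C(CC(C)(C)CO[Si](C)(C)C(C)(C)C)C(=O)C1(O)c1ccccc1 | intermediate
10 | 2-[3-(tert-butyldimethylsilyloxy)-2,2-dimethylpropyl]-4-hydroxy-3-methoxy-4-phenylbuta-1,3-dien-1-one (vinylketene, phenyl cis to the ketene-bearing carbon) | O=C=C(CC(C)(C)CO[Si](C)(C)C(C)(C)C)/C(OC)=C(/O)c1ccccc1 | intermediate
11 | rac-2-[3-(tert-butyldimethylsilyloxy)-2,2-dimethylpropyl]-4-hydroxy-3-methoxy-8aH-naphthalen-1-one (dienone before tautomerisation) | COC1=C(CC(C)(C)CO[Si](C)(C)C(C)(C)C)C(=O)C2C=CC=CC2=C1O | intermediate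
12 | 2-[3-(tert-butyldimethylsilyloxy)-2,2-dimethylpropyl]-3-methoxynaphthalene-1,4-diol | COc1c(CC(C)(C)CO[Si](C)(C)C(C)(C)C)c(O)c2ccccc2c1O | intermediate
13 | 2-[3-(tert-butyldimethylsilyloxy)-2,2-dimethylpropyl]-3-methoxynaphthalene-1,4-dione | COC1=C(CC(C)(C)CO[Si](C)(C)C(C)(C)C)C(=O)c2ccccc2C1=O | intermediate
14 | 2-(3-hydroxy-2,2-dimethylpropyl)-3-methoxynaphthalene-1,4-dione | COC1=C(CC(C)(C)CO)C(=O)c2ccccc2C1=O | intermediate
15 | geraniol | CC(C)=CCC/C(C)=C/CO | starting material
16 | (2S,3S)-2,3-epoxygeraniol | OC[C@H]1[C@@](C)(O1)CCC=C(C)C | intermediate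
17 | (2R,3S)-2,3-epoxy-1-iodo-3,7-dimethyloct-6-ene | IC[C@H]1[C@@](C)(O1)CCC=C(C)C | intermediate
18 | (S)-linalool | C=C[C@@](C)(O)CCC=C(C)C | intermediate
19 | (2E,6S)-6-hydroxy-2,6-dimethylocta-2,7-dienal | C=C[C@@](C)(O)CC/C=C(\C)C=O | intermediate
20 | (2E,6S)-6-hydroxy-2,6-dimethylocta-2,7-dienoic acid | C=C[C@@](C)(O)CC/C=C(\C)C(=O)O | intermediate
21 | (2E,6S)-6-hydroxy-2,6-dimethylocta-2,7-dienoic 2,4,6-trichlorobenzoic anhydride | C=C[C@@](C)(O)CC/C=C(\C)C(=O)OC(=O)c1c(Cl)cc(Cl)cc1Cl | intermediate
22 | 3-(3-methoxy-1,4-dioxo-1,4-dihydronaphthalen-2-yl)-2,2-dimethylpropyl (2E,6S)-6-hydroxy-2,6-dimethylocta-2,7-dienoate | C=C[C@@](C)(O)CC/C=C(\C)C(=O)OCC(C)(C)CC1=C(OC)C(=O)c2ccccc2C1=O | intermediate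
23 | CNP0111177.1, 3-(3-hydroxy-1,4-dioxo-1,4-dihydronaphthalen-2-yl)-2,2-dimethylpropyl (2E,6S)-6-hydroxy-2,6-dimethylocta-2,7-dienoate | C=C[C@@](C)(O)CC/C=C(\C)C(=O)OCC(C)(C)CC1=C(O)C(=O)c2ccccc2C1=O | target

**Step count**
Total: 14 steps. Longest linear sequence: 9 steps (1 to 23 through steps 1–7, 13 and 14). The acid branch is 5 steps (8–12) before the union.

**Steps most likely to fail**

Step 2. The halogen–lithium exchange at the neopentyl bromide may run partly through single-electron pathways (reduction or coupling of the alkyl group). The γ-silyloxy alkyllithium may also suffer a 1,4 oxygen-to-carbon silyl shift, and excess reagent may add twice to the squarate. The fallback sets out from bromide 2. Direct insertion of magnesium (Mg turnings activated with 1,2-dibromoethane, THF, reflux) should give [3-(tert-butyldimethylsilyloxy)-2,2-dimethylpropyl]magnesium bromide F1, formed without t-BuLi and with a less basic carbon–metal bond. Its addition to dimethyl squarate 3 in THF at −78 to −20 °C, with an NH4Cl quench, comes back to the route at hydroxycyclobutenone 5.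

Step 11. The selenium dioxide oxidation may stall at the allylic alcohol, over-oxidise, or trigger acid-promoted transposition or cyclisation of the tertiary allylic alcohol, so the enal may be formed with low chemoselectivity. The fallback sets out from (S)-linalool 18 and replaces steps 11 and 12. Ozonolysis restricted to the electron-rich trisubstituted alkene (O3, CH2Cl2/MeOH, −78 °C, Sudan red 7B as end-point indicator, then Me2S) should give (S)-4-hydroxy-4-methylhex-5-enal F2, which equilibrates with its lactol. Wittig olefination with ethyl 2-(triphenylphosphoranylidene)propanoate (toluene, 80 °C) should give ethyl (2E,6S)-6-hydroxy-2,6-dimethylocta-2,7-dienoate F3, with the E geometry expected of a stabilised ylide. Saponification (LiOH, THF/H2O, rt) comes back to the route at acid 20.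

Step 14. Hydroxide may attack the enoate ester in competition with the hindered C2 of the quinone, so that ester cleavage accompanies or outruns the unmasking. The fallback sets out from quinone 13 and changes the mask so that it is removed without base. Base-catalysed alkoxy exchange at C2 (allyl alcohol, cat. NaH, THF, 0 °C) should give 2-allyloxy-3-[3-(tert-butyldimethylsilyloxy)-2,2-dimethylpropyl]naphthalene-1,4-dione F4. Desilylation (HF·pyridine, THF) should give 2-allyloxy-3-(3-hydroxy-2,2-dimethylpropyl)naphthalene-1,4-dione F5. Yamaguchi esterification with acid 20 through anhydride 21 should give 3-(3-allyloxy-1,4-dioxo-1,4-dihydronaphthalen-2-yl)-2,2-dimethylpropyl (2E,6S)-6-hydroxy-2,6-dimethylocta-2,7-dienoate F6. Allyl transfer to morpholine catalysed by Pd(PPh3)4, a zerovalent palladium complex (THF, rt), is neutral toward the ester and comes back to the route at target 23.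

**Further compounds**
F1 | step 2 | [3-(tert-butyldimethylsilyloxy)-2,2-dimethylpropyl]magnesium bromide | CC(C)(C)[Si](C)(C)OCC(C)(C)C[Mg]Br
F2 | step 11 | (S)-4-hydroxy-4-methylhex-5-enal | C=C[C@@](C)(O)CCC=O
F3 | step 11 | ethyl (2E,6S)-6-hydroxy-2,6-dimethylocta-2,7-dienoate | C=C[C@@](C)(O)CC/C=C(\C)C(=O)OCC
F4 | step 14 | 2-allyloxy-3-[3-(tert-butyldimethylsilyloxy)-2,2-dimethylpropyl]naphthalene-1,4-dione | C=CCOC1=C(CC(C)(C)CO[Si](C)(C)C(C)(C)C)C(=O)c2ccccc2C1=O
F5 | step 14 | 2-allyloxy-3-(3-hydroxy-2,2-dimethylpropyl)naphthalene-1,4-dione | C=CCOC1=C(CC(C)(C)CO)C(=O)c2ccccc2C1=O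
F6 | step 14 | 3-(3-allyloxy-1,4-dioxo-1,4-dihydronaphthalen-2-yl)-2,2-dimethylpropyl (2E,6S)-6-hydroxy-2,6-dimethylocta-2,7-dienoate | C=C[C@@](C)(O)CC/C=C(\C)C(=O)OCC(C)(C)CC1=C(OCC=C)C(=O)c2ccccc2C1=O
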